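The rate constants are assumed; the flask was simulated.

3 questions stood over this flask: how much solid substrate had reacted by the end, how much product stood then, and how much starting material.

solid substrate 0.25 M; partner 0.275 M; reagent 0.500 M; time 12 h

- part of the solid substrate that has turned into other species by 12 h (what has only dissolved does not count)
- the product standing at 12 h, as a percentage of the solid substrate charged
- the starting material standing at 12 h, as a percentage of the solid substrate charged

- as a solid, counted per litre of solution: solid substrate
- at the start none of the solid substrate is in solution
- what has only dissolved of solid substrate counts as not reacted
- starting material means what is dissolved; the solid is not counted in it
- run time (flask): 12 h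

    open intermediate + second intermediate → product (k1 = 0.34 /M/s)
    starting material + reagent → open intermediate (k2 = 0.018 /M/s)
    solid substrate ⇌ starting material, rate k3*(cs3 - [starting material]) while solid is left; crystals form when [starting material] > cs3 (cs3 = 0.096 M, k3 = 0.0024 /s)
    reagent + partner → second intermediate (k4 = 0.0085 /M/s)

I drew the curve first. At the start, reagent went to partner at 4.21 M/h, while solid entered solution at 0.829 M/h at the very most, so second intermediate ran ahead and I counted conversion as product. The knee came from the solid: at that top speed the charge takes 0.301 h, longer than partner's half-life of 0.0453 h at charged reagent.

The level came from a count. Each product takes one reagent through starting material and one through partner, so I defined the shortfall Δ, both charges minus the reagent charge, 0.0250 M. Reagent is the limiting reagent, and when it ends with the solid dissolved, starting material plus partner must equal Δ.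

My first answer put Δ wholly on starting material, 10.0% of the charge. But once the solid is dissolved the two fall together, the logarithm of starting material moving s = 2.12 times as fast as that of partner. At the knee I assumed, roughly, starting material at its solubility, and with reagent assumed at half its charge I reckoned partner at 0.0274 M. Going round, I reckoned partner at 0.0145 M at the end, which gave 0.0105 M of starting material. Going round again, I reckoned partner at 0.00963 M. I committed to 6.15% starting material and 93.8% product.

The forecast gave 93.5% converted (90% to 97%), 93.5% product (90% to 97%) and 6.5% starting material (3% to 10%), holding that “The reagent is slightly short of total demand”.

The flask gave 93.4% converted, 93.4% product and 6.56% starting material.

By 6.00 h reagent stood at 0% of its charge. The flask's remaining starting material and partner came to 0.0250 M, which is Δ of 0.0250 M. In the neighbour flask with 0.85 M of reagent, Δ turned to a surplus, 38.2% of that charge, and 38% of its reagent stood at the end. Ten times the time left the conversion in the flask where it stood: at 120 h it held 93.4% product and 6.56% starting material.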